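**Compound numbers used throughout**

1 geranial; 2 allenylboronic acid pinacol ester; 3 (S)-homopropargylic alcohol; 4 hydroxy ynoate; 5 (2Z)-hydroxy ester (not isolated); 6 (S)-lactone; 7 (2Z,6E)-diol; 8 primary silyl ether; 9 4-acetoxybenzoic acid; 10 4-acetoxybenzoyl chloride; 11 silyl ether ester; 12 cyclisation precursor; 13 dioxanylium ion (not isolated); 14 ferutinin 4'-O-acetate; 15 4'-O-acetate of the target; 16 target.

## Analysis of the target

The target (16) is a daucane ester: a cyclopentane (ring A, C1–C5) is fused trans along C1–C5 to a seven-membered ring (ring B, C1, C5–C10). C1 is quaternary and carries CH3-15, C4 is a tertiary carbinol bearing the isopropyl group (C11–C13), C6 carries the 4-hydroxybenzoate, and C8 (with CH3-14) and C9 form a trisubstituted epoxide. The six stereocentres (1R,4R,5S,6S,8R,9S) are closely related: on ring A the C15 methyl, the C5–C6 bond and the C4 hydroxyl lie on the β-face and H5 and the isopropyl group on the α-face, while on ring B the ester oxygen is α and equatorial (H5 and H6 anti) and the epoxide oxygen is α, anti to the C15 methyl. The sensitive groups are the epoxide and the tertiary alcohol (both lost under acid), the phenolic ester (transesterification, acyl migration) and the free phenol. The difficulty is the cluster C1/C5/C4/C6 around the ring fusion: a quaternary carbon, a tertiary carbinol and a secondary ester on four contiguous atoms of a trans-hydroazulene, so a stepwise synthesis has to control each centre separately. The plan rests on the fact that the skeleton is an unrearranged farnesyl chain in which only two bonds, C10–C1 and C5–C4, are missing, and the epoxide position C8=C9 is the original 2,3-alkene of that chain. In addition the ester sits on C6, between the 2,3- and 6,7-alkenes of the chain, so its carbonyl oxygen can reach a cation at C4 through a six-membered ring, from the face of ring A on which the natural hydroxyl stands.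

## Retrosynthetic reasoning

**16 ⇒ 15.** The free phenol of 16 is carried as the aryl acetate 15 and released last by mild base-catalysed methanolysis. A free phenol would make the arene and the oxygen nucleophilic in the cationic step. An aryl acetate is cleaved far faster than the hindered secondary benzoate, so removal at the end is safe.

**15 ⇒ 14.** The two C–O bonds of the epoxide are cut, leaving the C8=C9 alkene of 14. The epoxide is placed late because it cannot survive acid. The forward step needs oxygen delivery to the α-face, which the axial C15 methyl on C1 should enforce.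

**14 ⇒ 12.** The C1–C10 and C4–C5 bonds and the C4–O bond are cut together, which unfolds both rings into the open chain of 12. These are the only skeletal bonds that a farnesyl chain lacks, so cutting here removes two rings and three stereocentres at once and leaves only C6 to be made beforehand. The forward reaction has to ionise the primary allylic alcohol, close ring B through the 1,7-mode and not the easier 1,6-mode, add anti across the (6E)-alkene, and pass the positive charge to C4, where the C6 ester oxygen delivers the hydroxyl through ion 13.

**12 ⇒ 11 ⇒ 8 + 10; 10 ⇒ 9.** The ester C–O bond at C6 is cut. The primary hydroxyl must be free in 12 but is the more reactive one, so it is carried as a silyl ether (8, 11) while the secondary alcohol is acylated with 10, the acid chloride of 9.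

**8 ⇒ 7 ⇒ 6.** The hard part of the chain is the (2Z)-trisubstituted alkene C8=C9. It is secured by taking 7 from lactone 6, whose ring holds C7 and C10 cis. Hydride reduction opens the ring without touching the geometry.

**6 ⇒ 5 ⇒ 4.** The C8–CH3 bond and the lactone C–O bond are cut. A syn carbocupration that transfers a methyl group to C8 of ynoate 4 gives the (2Z)-ester 5, which lactonises. Any (2E) isomer cannot cyclise and is removed at this point.

**4 ⇒ 3.** The bond between the alkyne carbon C9 and the ester carbon C10 is cut: carboxylation of the terminal alkyne of 3.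

**3 ⇒ 1 + 2.** The C6–C7 bond is cut next to the carbinol. An enantioselective propargylation of 1 with 2 sets C6, the only stereocentre the cascade needs, and brings in a three-carbon unit that becomes C7–C9.

## Alternatives that were turned down

Alternative 1: ring B from an arene by Birch reduction and dihalocarbene ring expansion.
- Disconnection: C5 is removed from ring B by cutting C5–C6 and C5–C1, which leaves a six-membered Birch diene, 1-methoxy-2,5-dimethylcyclohexa-1,4-diene A1.
- Key step: dibromocarbene cyclopropanates the electron-rich enol ether bond C6=C1 of A1. The gem-dibromocyclopropane then ionises one bromide and opens, which inserts C5 between C6 and C1 and, after loss of the O-methyl group, leaves 2-bromo-3,6-dimethylcyclohepta-2,5-dien-1-one A2.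
- For: cheap, scalable, fully known chemistry. In about three steps A2 holds the C6 oxygen, both methyls, the C8=C9 alkene and a bromine handle at C5. On reliability of the key step it is clearly stronger than the chosen route.
- Against: A2 is achiral and flat, so all six stereocentres remain. Ring A must be annulated across the tetrasubstituted C1=C5 enone of A2 with a quaternary C1 and a trans fusion, whereas annulations on such enones tend to give cis fusion. The C4 carbinol and the C6 reduction need further separate operations, and a realistic count is well above fifteen steps.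
- Comparison: the chosen strategy gives up the safe key step and gains C1, C5 and C4 in one operation from a single preset centre.

Alternative 2: chiral-pool ring A from terpinen-4-ol with allylsilane closure of ring B.
- Disconnection: the C6–C7 bond of ring B is cut. Ring A, with the C4 carbinol already in place, is derived from commercial (S)-terpinen-4-ol A3 by oxidative cleavage of its ring alkene and aldol reclosure to a cyclopentene carbaldehyde.
- Key step: the ring A aldehyde A4 carries a 2-silylated methallyl chain on C1. SnCl4 coordinates its formyl group at C6 and the alkene terminus C7 of the allylsilane adds to it. Departure of the silyl group from C9 moves the double bond to C8=C9 and closes ring B, giving dauc-8-ene-4,6-diol 4-triethylsilyl ether A5.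
- For: A3 supplies C4 with its isopropyl group in the correct absolute configuration. Seven-membered allylsilane–aldehyde closures are known. A5 has the C6 hydroxyl free beside a protected C4 oxygen, so the ester goes on without selectivity problems. On precedent and on C4 this route is stronger than the chosen one.
- Against: between A3 and A4 the quaternary C1 must be made by conjugate addition to a β,β-disubstituted enal next to the fully substituted C4, where the facial preference between a silyloxy and an isopropyl group is not predictable. C5 is epimerisable, C6 is created in the closure without an obvious control element, and the side chain of A4 is itself a multistep reagent.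
- Comparison: the chosen strategy derives the C1/C5 relationship from alkene geometry and the C6 relationship from allylic strain instead of from three independent diastereoselections, and it is shorter.

Alternative 3: divinylcyclopropane Cope rearrangement to ring B at quaternary C1.
- Disconnection: C1–C10 is cut in a retro-Cope sense. The precursor is the cis-divinylcyclopropane A6, in which cyclopropane C6–C7–C8 is flanked by the ring A alkene C5=C1 and the vinyl group C9=C10.
- Key step: thermal [3,3] rearrangement of A6 makes C1–C10 while C6–C8 breaks. Ring B appears as a 1,4-diene (C5=C6, C8=C9) in the hydroazulenone A7.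
- For: a thermal, stereospecific reaction through a boat transition state. The quaternary C1 is set cleanly from the cyclopropane configuration, and the C8 methyl and the C4 carbonyl are in place. On the reliability of the C1 centre it is stronger than the chosen route.
- Against: A7 has C5=C6 where the target needs H5 and the C6 oxygen. It therefore still requires regio- and face-selective hydration of one of two trisubstituted alkenes, a trans-selective introduction of H5, and isopropyl addition to C4. In A6 the C15 methyl sits on the alkene terminus cis to the cyclopropane and has to point into the boat, which slows such rearrangements. The enantiopure cis-cyclopropane with a quaternary carbon is a synthesis of its own.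
- Comparison: the chosen strategy arrives directly at the right oxidation level at C4, C5 and C6.

Key step: step 9

## Route

Assumption: geranial (1) is used as the geometrically pure (2E) isomer. Atoms are referred to by daucane numbers also in open-chain compounds; locants inside compound names are IUPAC locants.

Step 1
Reactants: 1 geranial; 2 allenylboronic acid pinacol ester
Product: 3 (4S,5E)-6,10-dimethylundeca-5,9-dien-1-yn-4-ol
Conditions: TRIP (3,3'-bis(2,4,6-triisopropylphenyl)-BINOL hydrogen phosphate, 5 mol %, enantiomer giving the (S)-alcohol), 4 Å MS, toluene, −20 °C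
Reagents that add atoms: none
Why: Chiral phosphoric acid-catalysed propargylation of an aldehyde with an allenylboronate (SE2' addition through a closed six-membered transition state); enals are suitable substrates and only 1,2-addition is possible. The catalyst sets C6 as (S), the one stereocentre carried into the cascade.

Step 2
Reactants: 3 (4S,5E)-6,10-dimethylundeca-5,9-dien-1-yn-4-ol
Product: 4 methyl (5S,6E)-5-hydroxy-7,11-dimethyldodeca-6,10-dien-2-ynoate
Conditions: n-BuLi (2.1 equiv), THF, −78 °C; ClCO2Me (1.0 equiv), −78 °C; aq. NH4Cl
Reagents that add atoms: methyl chloroformate, COC(=O)Cl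
Why: C-Acylation of a lithium acetylide; in the dianion the acetylide carbon is far more nucleophilic than the aggregated lithium alkoxide at −78 °C, and the stereocentre is not involved.

Step 3
Reactants: 4 methyl (5S,6E)-5-hydroxy-7,11-dimethyldodeca-6,10-dien-2-ynoate
Product: 6 (6S)-6-[(1E)-2,6-dimethylhepta-1,5-dien-1-yl]-4-methyl-5,6-dihydro-2H-pyran-2-one, via (2Z)-hydroxy ester 5 (not isolated)
Conditions: Me2CuLi (2.5 equiv), THF, −78 °C; AcOH, −78 °C, then warm to rt
Reagents that add atoms: lithium dimethylcuprate, [Li+].C[Cu-]C
Why: Syn carbocupration of the ynoate puts the new methyl on C8 cis to H9, so C7 is cis to the ester carbon C10. Cold protonation keeps this geometry, and the (2Z)-hydroxy ester 5 closes to the six-membered lactone, which a (2E) isomer cannot do.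

Step 4
Reactants: 6 (6S)-6-[(1E)-2,6-dimethylhepta-1,5-dien-1-yl]-4-methyl-5,6-dihydro-2H-pyran-2-one
Product: 7 (2Z,5S,6E)-3,7,11-trimethyldodeca-2,6,10-triene-1,5-diol
Conditions: i-Bu2AlH (3.5 equiv), CH2Cl2, −78 → −20 °C; aq. potassium sodium tartrate
Reagents that add atoms: none
Why: 1,2-Reduction of an α,β-unsaturated lactone to the allylic diol; the ring-enforced Z geometry of C8=C9 is carried unchanged into the open chain.

Step 5
Reactants: 7 (2Z,5S,6E)-3,7,11-trimethyldodeca-2,6,10-triene-1,5-diol
Product: 8 (2Z,5S,6E)-1-[(tert-butyldimethylsilyl)oxy]-3,7,11-trimethyldodeca-2,6,10-trien-5-ol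
Conditions: TBSCl (1.05 equiv), imidazole, CH2Cl2, −20 °C
Reagents that add atoms: tert-butyldimethylsilyl chloride, CC(C)(C)[Si](C)(C)Cl
Why: Selective silylation on steric grounds: the primary allylic hydroxyl reacts much faster than the secondary one next to the trisubstituted alkene.

Step 6
Reactants: 9 4-(acetyloxy)benzoic acid
Product: 10 4-(acetyloxy)benzoyl chloride
Conditions: (COCl)2, DMF (cat.), CH2Cl2, 0 °C → rt
Reagents that add atoms: oxalyl chloride, O=C(Cl)C(Cl)=O
Why: Acid chloride formation through the catalytic chloroiminium species; the aryl acetate is inert under these conditions.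

Step 7
Reactants: 8 (2Z,5S,6E)-1-[(tert-butyldimethylsilyl)oxy]-3,7,11-trimethyldodeca-2,6,10-trien-5-ol; 10 4-(acetyloxy)benzoyl chloride
Product: 11 (2Z,5S,6E)-1-[(tert-butyldimethylsilyl)oxy]-3,7,11-trimethyldodeca-2,6,10-trien-5-yl 4-(acetyloxy)benzoate
Conditions: Et3N, DMAP (10 mol %), CH2Cl2, 0 °C
Reagents that add atoms: none
Why: DMAP-catalysed acylation of a secondary allylic alcohol; the acid chloride is far more reactive than the aryl acetate, and under basic conditions C6 does not ionise, so its configuration is retained.

Step 8
Reactants: 11 (2Z,5S,6E)-1-[(tert-butyldimethylsilyl)oxy]-3,7,11-trimethyldodeca-2,6,10-trien-5-yl 4-(acetyloxy)benzoate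
Product: 12 (2Z,5S,6E)-1-hydroxy-3,7,11-trimethyldodeca-2,6,10-trien-5-yl 4-(acetyloxy)benzoate
Conditions: HF·pyridine, pyridine, THF, 0 °C → rt
Reagents that add atoms: none
Why: Fluoride cleavage of a primary silyl ether under buffered, non-basic conditions, which leave the aryl acetate and the allylic ester untouched and give no acyl migration.

Step 9
Reactants: 12 (2Z,5S,6E)-1-hydroxy-3,7,11-trimethyldodeca-2,6,10-trien-5-yl 4-(acetyloxy)benzoate
Product: 14 ferutinin 4'-O-acetate, via dioxanylium ion 13 (not isolated)
Conditions: confined chiral imidodiphosphorimidate Brønsted acid (IDPi, 5 mol %, enantiomer matched to 12), (CF3)3COH/CHCl3 1:4, 0.01 M, −40 → −20 °C; aq. NaHCO3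
Reagents that add atoms: water, O (the molecule released on ionisation is taken up again; its oxygen ends in the ester carbonyl)
Why: Proposed new method: the acid ionises the primary (2Z)-allylic alcohol, and the cisoid allyl cation, folded inside the catalyst pocket, is attacked at C10 by C1 of the (6E)-alkene while the C4=C11 alkene bonds to C5 from the opposite face, so that no free secondary cation has to form at C5. A 1,2-hydride shift from C4 to C11 then gives the tertiary C4 cation, which the carbonyl oxygen of the C6 ester captures as dioxanylium ion 13; the water released at the start adds to its acyl carbon and the bond to the tertiary oxygen breaks, which returns the aroyl group to O6 and the proton to the catalyst. The closest known reaction types are the tail-to-head cyclisation of neryl and farnesyl derivatives in confined Brønsted acids and supramolecular capsules and the capture of carbocations by a neighbouring acyloxy group. Ring B closes in the 7-endo mode with respect to the C5=C1 alkene (anti-Markovnikov), ring A in the 5-exo mode with respect to the C4=C11 alkene. C1 and C5 are set by anti addition across the (6E)-alkene, which makes the ring fusion trans, and their absolute sense comes from C6: allylic 1,3-strain with the C15 methyl holds H6 in the alkene plane, the tether to C10 and the aroyloxy group then lie on opposite faces, and C10 can reach C1 only on the face that gives 1β-CH3 and 5α-H. C4 is set by intramolecular delivery of the ester oxygen, which can reach the planar cation only on the face of ring A that carries C6 (β). The selectivity needed beyond this is 1,7- over 1,6-closure, which the substrate does not provide and the confined catalyst has to enforce by holding the C4=C11 alkene behind C5.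

Step 10
Reactants: 14 ferutinin 4'-O-acetate
Product: 15 4'-O-acetate of the target (8α,9α-epoxide)
Conditions: mCPBA (1.1 equiv), NaHCO3, CH2Cl2, 0 °C
Reagents that add atoms: 3-chloroperoxybenzoic acid, OOC(=O)c1cccc(Cl)c1
Why: Prilezhaev epoxidation of the only alkene; syn delivery of oxygen to the α-face, anti to the axial C15 methyl that stands 1,3 to C9, sets C8 and C9. The bicarbonate buffer protects the epoxide and the tertiary alcohol from acid.

Step 11
Reactants: 15 4'-O-acetate of the target
Product: 16 target
Conditions: K2CO3 (0.2 equiv), MeOH, 0 °C; aq. NH4Cl
Reagents that add atoms: none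
Why: Base-catalysed transesterification; the aryl acetate, with a phenoxide leaving group, is methanolysed far faster than the hindered secondary benzoate, which becomes still less electrophilic once its para oxygen is a phenoxide. The epoxide is stable to carbonate.

## Compound list

1 | geranial, (2E)-3,7-dimethylocta-2,6-dienal | CC(C)=CCC/C(C)=C/C=O | starting material
2 | allenylboronic acid pinacol ester, 4,4,5,5-tetramethyl-2-(propa-1,2-dien-1-yl)-1,3,2-dioxaborolane | C=C=CB1OC(C)(C)C(C)(C)O1 | starting material
3 | (4S,5E)-6,10-dimethylundeca-5,9-dien-1-yn-4-ol | C#CC[C@H](O)/C=C(\C)CCC=C(C)C | intermediate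
4 | methyl (5S,6E)-5-hydroxy-7,11-dimethyldodeca-6,10-dien-2-ynoate | COC(=O)C#CC[C@H](O)/C=C(\C)CCC=C(C)C | intermediate
5 | methyl (2Z,5S,6E)-5-hydroxy-3,7,11-trimethyldodeca-2,6,10-trienoate | COC(=O)/C=C(/C)C[C@H](O)/C=C(\C)CCC=C(C)C | intermediate (not isolated)
6 | (6S)-6-[(1E)-2,6-dimethylhepta-1,5-dien-1-yl]-4-methyl-5,6-dihydro-2H-pyran-2-one | O=C1C=C(C)C[C@H](O1)/C=C(\C)CCC=C(C)C | intermediate
7 | (2Z,5S,6E)-3,7,11-trimethyldodeca-2,6,10-triene-1,5-diol | OC/C=C(/C)C[C@H](O)/C=C(\C)CCC=C(C)C | intermediate
8 | (2Z,5S,6E)-1-[(tert-butyldimethylsilyl)oxy]-3,7,11-trimethyldodeca-2,6,10-trien-5-ol | CC(C)(C)[Si](C)(C)OC/C=C(/C)C[C@H](O)/C=C(\C)CCC=C(C)C | intermediate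
9 | 4-(acetyloxy)benzoic acid | CC(=O)Oc1ccc(cc1)C(O)=O | starting material
10 | 4-(acetyloxy)benzoyl chloride | CC(=O)Oc1ccc(cc1)C(Cl)=O | intermediate
11 | (2Z,5S,6E)-1-[(tert-butyldimethylsilyl)oxy]-3,7,11-trimethyldodeca-2,6,10-trien-5-yl 4-(acetyloxy)benzoate | CC(C)(C)[Si](C)(C)OC/C=C(/C)C[C@H](OC(=O)c1ccc(OC(C)=O)cc1)/C=C(\C)CCC=C(C)C | intermediate
12 | (2Z,5S,6E)-1-hydroxy-3,7,11-trimethyldodeca-2,6,10-trien-5-yl 4-(acetyloxy)benzoate, i.e. (2Z,6E)-5-(4-acetoxybenzoyloxy)farnesol | OC/C=C(/C)C[C@H](OC(=O)c1ccc(OC(C)=O)cc1)/C=C(\C)CCC=C(C)C | intermediate
13 | 2-(4-acetoxyphenyl)-1,3-dioxan-2-ylium ion bridging O4 and O6 of the dauc-8-ene skeleton | CC(C)[C@]1(O2)CC[C@]3(C)CC=C(C)C[C@H]([O+]=C2c4ccc(OC(C)=O)cc4)[C@H]31 | intermediate (not isolated)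
14 | ferutinin 4'-O-acetate, (3R,3aS,4S,8aR)-3-hydroxy-6,8a-dimethyl-3-(propan-2-yl)-1,2,3,3a,4,5,8,8a-octahydroazulen-4-yl 4-(acetyloxy)benzoate | CC(C)[C@]1(O)CC[C@]2(C)CC=C(C)C[C@H](OC(=O)c3ccc(OC(C)=O)cc3)[C@H]21 | intermediate
15 | 8α,9α-epoxy-4β-hydroxydaucan-6α-yl 4-(acetyloxy)benzoate | CC(C)[C@]1(O)CC[C@]2(C)C[C@@H]3O[C@]3(C)C[C@H](OC(=O)c3ccc(OC(C)=O)cc3)[C@H]21 | intermediate
16 | 8α,9α-epoxy-4β-hydroxydaucan-6α-yl 4-hydroxybenzoate (1R,4R,5S,6S,8R,9S) | CC(C)[C@]1(O)CC[C@]2(C)C[C@@H]3O[C@]3(C)C[C@H](OC(=O)c3ccc(O)cc3)[C@H]21 | target

## Step count and least certain steps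

Total: 11 steps. Longest linear sequence: 10 steps from geranial (steps 1–5 and 7–11); step 6 is a one-step side branch.

**Step 9 (key step, beyond known chemistry).** Four processes are most likely to derail it. The first is closure in the 1,6-mode (Markovnikov, six-membered ring) followed by proton loss, which is the default path in solution. The second is interception of the developing charge at C5 by the neighbouring ester carbonyl as a five-membered acyloxonium ion; in the reactive conformation that carbonyl sits on the face from which the C4=C11 alkene must arrive. The third is ionisation at C6, whose allylic aroyloxy group is itself a leaving group, with loss or 1,3-shift of the ester. The fourth is proton loss from the C4 or C11 cation before oxygen delivery: a model of the trans-fused ion suggests that O6 (equatorial on ring B) and the β-face of C4 can be spanned only by a twisted six-membered ring, not a chair, so the bridge is strained. Within the strategy, the first variables to screen are the confining host (other IDPi pockets, or the hexameric C-undecylresorcin[4]arene capsule with catalytic HCl in wet CHCl3) and the match between catalyst and substrate enantiomers.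

Fallback (known reactions only): the cascade is given up and ring B is closed by olefin metathesis on a preformed ring A unit. The sequence sets out from acid chloride 10, the only compound of the route it uses, together with commercial materials, and comes back to the route at 14. 3-Ethoxycyclopent-2-en-1-one F1 is treated with allylmagnesium bromide and then dilute HCl (Stork–Danheiser transposition) to give 3-(prop-2-en-1-yl)cyclopent-2-en-1-one F2. Copper-catalysed asymmetric conjugate addition of MeMgBr (Cu(OTf)2, chiral N-heterocyclic carbene ligand) creates the quaternary C1, and the enolate is trapped with Me3SiCl as (R)-trimethyl{[3-methyl-3-(prop-2-en-1-yl)cyclopent-1-en-1-yl]oxy}silane F3, which fixes the enolate on the C5 side. 3-Methylbut-3-en-1-ol F4 is oxidised with Dess–Martin periodinane to 3-methylbut-3-enal F5. The enolate regenerated from the silyl enol ether (MeLi, then ZnCl2, −78 °C) adds to this aldehyde through a chair transition state, anti to the allyl group, to give the anti aldol (2S,3R)-2-[(1S)-1-hydroxy-3-methylbut-3-en-1-yl]-3-methyl-3-(prop-2-en-1-yl)cyclopentan-1-one F6. i-PrMgCl/CeCl3 then adds to the C4 ketone anti to the C5 side chain to give (1R,2S,3R)-2-[(1S)-1-hydroxy-3-methylbut-3-en-1-yl]-3-methyl-1-(propan-2-yl)-3-(prop-2-en-1-yl)cyclopentan-1-ol F7. The second-generation Grubbs catalyst (CH2Cl2, reflux) closes ring B at C8=C9 to F8, and its secondary hydroxyl, the only acylable one, is esterified with 10 (pyridine, DMAP) to give 14. The weak point of this fallback is the C5 selectivity of the aldol, which rests only on the size difference between allyl and methyl on C1; the C5 epimer would have to be separated at the aldol or the diol stage.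

**Step 1.** Enantiofacial discrimination may be insufficient on a β,β-disubstituted enal, which is less electrophilic than the usual substrates, and the enal may undergo E/Z isomerisation under acid catalysis. Fallback by resolution, setting out from 1 and rejoining at 3: zinc-mediated Barbier propargylation (Zn, propargyl bromide, THF/aq. NH4Cl) gives racemic 6,10-dimethylundeca-5,9-dien-1-yn-4-ol F9. Lipase-catalysed kinetic resolution (Novozym 435, vinyl acetate, hexane) acetylates the (R)-enantiomer to (4R,5E)-6,10-dimethylundeca-5,9-dien-1-yn-4-yl acetate F10 and leaves (S)-alcohol 3, which is separated by chromatography.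

**Step 2.** O-Acylation of the lithium alkoxide may compete with C-acylation of the acetylide. Fallback, from 3 directly to 4 without a dianion: palladium-catalysed oxidative methoxycarbonylation of the terminal alkyne (PdCl2 cat., CuCl2, NaOAc, CO 1 atm, MeOH, rt), which tolerates the free hydroxyl. No new compound is involved.

**Step 10.** Facial selectivity may be low or reversed, since the β-face is shielded only by a methyl two bonds away while the α-face carries the C6 aroyloxy group. Fallback, from 14 to 16: a halohydrin sequence, which places the epoxide oxygen on the face opposite to the one the electrophile prefers. NBS in THF/H2O at 0 °C gives 9β-bromo-4β,8α-dihydroxydaucan-6α-yl 4-(acetyloxy)benzoate F11 by anti opening of the β-bromonium ion at the tertiary C8. K2CO3 in MeOH then closes the 8α,9α-epoxide by displacement of bromide and cleaves the aryl acetate in the same operation, arriving directly at 16.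

## Further compounds

F1 | step 9 | 3-ethoxycyclopent-2-en-1-one | CCOC1=CC(=O)CC1
F2 | step 9 | 3-(prop-2-en-1-yl)cyclopent-2-en-1-one | C=CCC1=CC(=O)CC1
F3 | step 9 | (R)-trimethyl{[3-methyl-3-(prop-2-en-1-yl)cyclopent-1-en-1-yl]oxy}silane | C=CC[C@@]1(C)CCC(O[Si](C)(C)C)=C1
F4 | step 9 | 3-methylbut-3-en-1-ol | CC(=C)CCO
F5 | step 9 | 3-methylbut-3-enal | CC(=C)CC=O
F6 | step 9 | (2S,3R)-2-[(1S)-1-hydroxy-3-methylbut-3-en-1-yl]-3-methyl-3-(prop-2-en-1-yl)cyclopentan-1-one | C=CC[C@@]1(C)CCC(=O)[C@@H]1[C@@H](O)CC(C)=C
F7 | step 9 | (1R,2S,3R)-2-[(1S)-1-hydroxy-3-methylbut-3-en-1-yl]-3-methyl-1-(propan-2-yl)-3-(prop-2-en-1-yl)cyclopentan-1-ol | CC(C)[C@]1(O)CC[C@](C)(CC=C)[C@H]1[C@@H](O)CC(C)=C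
F8 | step 9 | (3R,3aS,4S,8aR)-6,8a-dimethyl-3-(propan-2-yl)-1,2,3,3a,4,5,8,8a-octahydroazulene-3,4-diol | CC(C)[C@]1(O)CC[C@]2(C)CC=C(C)C[C@H](O)[C@H]21
F9 | step 1 | racemic (5E)-6,10-dimethylundeca-5,9-dien-1-yn-4-ol | C#CCC(O)/C=C(\C)CCC=C(C)C
F10 | step 1 | (4R,5E)-6,10-dimethylundeca-5,9-dien-1-yn-4-yl acetate | C#CC[C@@H](OC(C)=O)/C=C(\C)CCC=C(C)C
F0 | step 2 | none | none
F11 | step 10 | 9β-bromo-4β,8α-dihydroxydaucan-6α-yl 4-(acetyloxy)benzoate | CC(C)[C@]1(O)CC[C@]2(C)C[C@@H](Br)[C@](C)(O)C[C@H](OC(=O)c3ccc(OC(C)=O)cc3)[C@H]21
A1 | alternative 1 | 1-methoxy-2,5-dimethylcyclohexa-1,4-diene | COC1=C(C)CC=C(C)C1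
A2 | alternative 1 | 2-bromo-3,6-dimethylcyclohepta-2,5-dien-1-one | O=C1CC(C)=CCC(C)=C1Br
A3 | alternative 2 | (S)-terpinen-4-ol, (1S)-4-methyl-1-(propan-2-yl)cyclohex-3-en-1-ol | CC1=CC[C@](O)(C(C)C)CC1
A4 | alternative 2 | (1R,2R,5R)-2-methyl-2-[3-methyl-2-(trimethylsilyl)but-3-en-1-yl]-5-(propan-2-yl)-5-[(triethylsilyl)oxy]cyclopentane-1-carbaldehyde (silyl-bearing carbon unassigned) | CC(C)[C@]1(O[Si](CC)(CC)CC)CC[C@](C)(CC([Si](C)(C)C)C(C)=C)[C@H]1C=O
A5 | alternative 2 | dauc-8-ene-4,6-diol 4-triethylsilyl ether | CC(C)[C@]1(O[Si](CC)(CC)CC)CC[C@]2(C)CC=C(C)C[C@H](O)[C@H]21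
A6 | alternative 3 | 2-[(1R,2R)-2-ethenyl-2-methylcyclopropyl]-3-methylcyclopent-2-en-1-one | O=C1CCC(C)=C1[C@@H]1C[C@]1(C)C=C
A7 | alternative 3 | (3aR)-3a,6-dimethyl-3,3a,4,7-tetrahydroazulen-1(2H)-one | O=C1CC[C@]2(C)CC=C(C)CC=C12
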